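A small charge: 8.8 mM of initiator stands against 1.5 M of starting material in the gamma flask, and you must judge what more time, heat or removal of product can add.

all flasks: starting material 1.5 M; reagent 2.25 M; initiator 8.8 mM

|  | temperature | remark | time |
|---|---|---|---|
| gamma | 70 °C | the very flask that is asked about, followed so far |  |
| eta | 65 °C | run made earlier |  |
| flask | 70 °C |  | 2.5 d |

| run | time / h | product / % | starting material / % |
|---|---|---|---|
| gamma | 8.00 | 38 | 51 |
| gamma | 20.0 | 62 | 18 |
| gamma | 40.0 | 76 | 7 |
| gamma | 60.0 | 80 | 4 |
| eta | 8.00 | 28 | 62 |
| eta | 20.0 | 52 | 31 |
| eta | 40.0 | 70 | 13 |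
| eta | 60.0 | 77 | 5 |

(standard deviation of a reading: 1.5 percentage points)

- product, in percent of the starting material first charged, at 2.5 d
- which option adds most product ("none" when 2 percentage points or less is all one gets) (north / south-west / north-east / none)
- product present, with what was taken out counted in, in percent of the starting material first charged, after south-west
- product present, with what was taken out counted in, in percent of the starting material first charged, after north-east

- north: change nothing and wait 30 h more
- south-west: at 2.5 d raise the temperature by 10 K, then wait 30 h
- north-east: at 2.5 d take out 90 % of the product then present, then wait 30 h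

- removed product is counted in

Read the gamma flask at 2.5 d: product stands at 80 %. Now define the turnover constant κ: product made per hour, divided by the free starting material, a pseudo-first-order constant. Replace the curve by its mean. The area under the starting-material readings is 13.8 h of full charge, so κ is 0.0581 h⁻¹. Check the error: the first interval gives 0.0629 h⁻¹, and 20.0 h to 40.0 h gives 0.0560 h⁻¹. Product doubled from 8.00 h to 40.0 h and these two readings of κ stay close, so I expect north-east to match north.

Now bracket the gain from waiting. From above, hold [starting material] at its last reading: 7 percentage points. From below, let it drain with nothing returned: 3.3 points. Tighten: the missing share of the gamma readings went from 20.0 % at 20.0 h to 16.0 % at 60.0 h, so some of it may be returning, and the last readings show starting material falling at 0.0280 h⁻¹, slower than κ. Falling so, it gives 4.7 points.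

For heat, the eta run gives κ = 0.0422 h⁻¹. Squaring that step for 10 K makes κ 0.110 h⁻¹. The bracket becomes 3.9 points to 13 points, tightened to 6.6 points. I commit to south-west, 86.6 %, and north-east, 84.7 %.

The forecast gives 80 % now, none as best, 82 % after south-west and 82 % after north-east, its north-east gain standing below my lower bound: “No option clearly exceeds 2 points.”

The flask gives 79.8 % and best south-west, with gains of 4.7 points for north, 9.3 points for south-west and 4.7 points for north-east, so 89.0 % and 84.5 %.

    starting material + initiating radical → chain carrier (k = 37000 M⁻¹ min⁻¹, Ea = 37.0 kJ mol⁻¹)
    reagent + chain carrier → product + initiating radical (k = 12000 M⁻¹ s⁻¹, Ea = 45.0 kJ mol⁻¹)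
    starting material ⇌ dormant form (K = 1.80, k = 4.20 × 10⁻⁴ min⁻¹, Ea = 115 kJ mol⁻¹, ΔH = 8.00 kJ mol⁻¹)
    2 chain carrier → ended chains A (k = 4.60 × 10⁸ M⁻¹ s⁻¹, Ea = 15.0 kJ mol⁻¹)
    initiator → 2 initiating radical (k = 1.30 × 10⁻⁴ min⁻¹, Ea = 114 kJ mol⁻¹)
    2 initiating radical → ended chains B (k = 2.00 × 10⁷ M⁻¹ s⁻¹, Ea = 17.0 kJ mol⁻¹)
    (constants at 70 °C)

With the hot κ, the south-west gain asks for a mean free starting material of 2.81 %, above the 2.00 % of my tightened reckoning. Part of that gain comes from the backward run from dormant form to starting material: the run without it leaves south-west a gain of 0.34 points, not 9.3 points. The flask stands at 79.8 % at 2.5 d in part through the time allowed together with the step from two initiating radical to ended chains B: left to 600 h it gives 98.7 %, and without that step 98.3 % at 2.5 d.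

In the neighbour flask with 0.0035 M of initiator, I scale κ with the root of the initiator, to 0.0366 h⁻¹. On the area under the gamma readings that gives 50.5 %, and with no missing share 88.9 %; that neighbour gives 68.2 %.

The readings were generated by integration for substances that don't exist, and the scatter is random.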